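The runs come from a simulation for substances that don't exist, noise included.

**The level.** 28.2 % of the substrate charged is what ash and alder both show at 2.50 min, though alder starts with twice the [substrate] of ash. Their percent curves run together, as at 0.833 min with 16.9 % and 16.7 %, so midnight, whose [substrate] of 0.10 M lies between them and whose portions are the same, can be read from them.

| flask | substrate | catalyst | remark | time |
|---|---|---|---|---|
| ash | 0.067 M | 1.6 mM (in portions, 4) | run made earlier; portions every 25 s |  |
| alder | 0.15 M | 1.6 mM (in portions, 4) | run made earlier; portions every 25 s |  |
| spring | 0.10 M | 1.6 mM | everything together at the start | 5.0 min |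
| midnight | 0.10 M | 1.6 mM (in portions, 4) | the portions of catalyst follow each other after 25 s, the first at the start | 2.5 min |

| run | time / min | product / % |
|---|---|---|
| ash | 0.200 | 0.2 |
| ash | 0.333 | 4.5 |
| ash | 0.500 | 9.3 |
| ash | 0.833 | 16.9 |
| ash | 1.50 | 25.7 |
| ash | 2.50 | 28.2 |
| alder | 0.167 | 1.6 |
| alder | 0.500 | 8.1 |
| alder | 0.833 | 16.7 |
| alder | 1.33 | 24.1 |
| alder | 2.00 | 27.6 |
| alder | 2.50 | 28.2 |

(scatter of a reading: 0.5 percentage points)

- the winner by amount of product, in percent of the substrate charged; "neither" if no more than 2 percentage points parts them (spring / midnight / neither)
- how much product is there at the end, in percent of the substrate charged: spring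
- how much product is there at the end, in percent of the substrate charged: midnight

- the numbers in the tables scatter by 0.5 percentage points (one standard deviation)

**Closing rate.** The last portion goes in at 1.25 min, so the later readings come after the whole charge of catalyst has been added. From 25.7 % in ash at 1.50 min to alder's 27.6 % at 2.00 min and 28.2 % at 2.50 min, the rises are 1.9 percentage points and then 0.6 points. If the gap shrinks by a steady factor, this gives the closing half-life, the time in which the gap below the final level halves, as 0.301 min. It is a reading, and it carries the scatter of 0.5 points. The same rises put the final level at 28.5 %.

**The ladder.** The closing half-life, as read, is shorter than the 0.42 min between portions. At the start hardly any product stands: ash reads 0.2 % at 0.200 min. At 2.5 min, midnight should read like ash and alder, 28.2 %, with 0.30 points still to come. Spring has its whole charge of catalyst in from the start and runs for 5.0 min, which is 16.6 closing half-lives as read, so my reckoning, assuming the same level, puts it at 28.5 %. That lead is less than the margin of 2 points, which makes neither the winner.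

**The forecast.** It gives 28.2 % for spring, lower than my level, and 28.1 % for midnight, with neither as the winner: “The two are indistinguishable”.

**The flask.** Spring gives 29.1 % and midnight 28.3 %, so the winner is neither, with 0.80 points between them. Spring ends with 29.1 % product beside 70.9 % intermediate and 0.0304 % substrate.

    substrate → intermediate (k = 0.0270 s⁻¹)
    catalyst + intermediate ⇌ catalyst + product (K = 0.410, k = 30.0 M⁻¹ s⁻¹)
    catalyst ⇌ dormant form (K = 1.50, k = 0.0130 s⁻¹)

**Second flask.** The closing half-life read from ash and alder is a scattered reading, so the count of 16.6 in 5.0 min is an estimate; by the 0.533 min relaxation half-life of catalyst and dormant form in spring, the same time is 9.38 half-lives. The neighbour of spring with 0.25 M of substrate, given that same time, ends at 29.1 %.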